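The readings of both earlier flasks obey one balance: starting material and product together stay near 100% of the charge, within the scatter.

| setting | spring | winter | flask |
|---|---|---|---|
| starting material | 0.22 M | 0.33 M | 0.22 M |
| partner | 0.33 M | 0.33 M | 0.330 M |
| remark | the very flask that is asked about, followed so far | run made earlier |  |
| time |  |  | 3.0 h |

| run | time / min | product / % | starting material / % |
|---|---|---|---|
| spring | 8.00 | 11.1 | 89.8 |
| spring | 20.0 | 14.3 | 85.9 |
| spring | 40.0 | 16.9 | 83.4 |
| spring | 60.0 | 15.6 | 83.8 |
| spring | 80.0 | 16.0 | 82.6 |
| spring | 120 | 17.4 | 83.8 |
| spring | 150 | 17.5 | 83.0 |
| winter | 1.00 | 2.5 | 95.6 |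
| winter | 1.50 | 6.0 | 93.7 |
| winter | 2.50 | 7.2 | 93.2 |
| winter | 4.00 | 6.2 | 93.2 |
| winter | 6.00 | 9.5 | 90.0 |
| winter | 10.0 | 9.0 | 90.9 |
| winter | 15.0 | 11.4 | 89.2 |

(readings scatter by 1 percentage point)

- Monday's: change nothing and wait 50 min more
- Wednesday's: at 3.0 h add partner, 100% of the amount charged, then wait 50 min
- Thursday's: at 3.0 h add starting material, 50.0% of the amount charged, then wait 50 min
- Friday's: at 3.0 h take out 90% of the leaving ligand then present, then wait 50 min

- additions bring no volume worth counting
- a reading or a percentage of product counts all its forms, free or not

- product, in percent of the starting material first charged, at 3.0 h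
- the remedy with the largest gain of product, or "none" below 2 percentage points (Monday's / Wednesday's / Thursday's / Friday's / none)
- product present, in percent of the starting material first charged, after Wednesday's
- product present, in percent of the starting material first charged, after Friday's

I drew the spring flask first. Product rose steeply to 11.1% by 8.00 min, then gained 3.2 percentage points in the next 12.0 min. From 40.0 min on, its five readings spanned 1.9 points, about twice the scatter, so I averaged them into a level of 16.7%, with 83.3% starting material beside it. The mean slope up to 8.00 min, carried straight on, meets that level at 12.0 min, which I took as the knee. My own figure for the spring flask at 3.0 h was therefore this level.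

That level means c(product) = 0.0367 M and c(starting material) = 0.183 M. I took each product to come with one leaving ligand that holds the reaction back, so I carried the level quotient, c(product) squared over c(starting material) at the level, 0.00735 M. Both flasks had 0.330 M partner, so this quotient held that charge fixed, and I meant it for starting material charged at the start. For the winter flask it gave a level of 0.0457 M, or 13.8% of its charge, and its last reading of 11.4% lay below that.

The forecast gave 17% now, 23.4% after Wednesday's and 25% after Friday's, and it named Friday's as best, holding that the level “points to an equilibrium rather than a dead reaction”.

The flask gave 17.3%. Wednesday's gained 6.5 points, reaching 23.7%, which made Wednesday's the best remedy. Friday's reached 17.5%, 7.5 points under the forecast.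

    2 partner → homo dimer (k = 0.0200 /M/s)
    starting material ⇌ intermediate + leaving ligand (K = 7.90 × 10⁻⁶ M, k = 0.00190 /s)
    crystals ⇌ product, rate k3*(cs3 - [product]) while solid is left; crystals form when [product] > cs3 (solubility = 11.0 mM, k = 0.410 /s)
    partner + intermediate → product (k = 5.60 /M/s)

On Thursday's, the starting material put into the flask came in sum to the winter charge, so the quotient, stretched past the charges it was meant for, gave 20.8% of the first charge, but that dose came at 3.0 h and the flask gained 0.15 points. Partner, the limiting reagent of this flask, stood at 0.165% of its charge at 3.0 h, before any dose, beside 0.146 M homo dimer. For the neighbour charged with 0.55 M starting material at the start and the same partner, the quotient gave 0.0600 M, or 10.9%, and that flask gave 10.6% at 3.0 h. This flask had nearly come to rest: at 1800 min, ten times the time, product stood at 17.5%, 0.20 points above its value at 3.0 h.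

The earlier runs and the new flask come from a simulation with made-up constants, noise included.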